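Compound numbers used throughout (full list after the steps): 1 tetramethoxybenzene, 2 chloroacetyl chloride, 3 chloromethyl ketone, 4 trimethoxybenzofuranone, 5 trihydroxybenzofuranone, 6 tris-MOM benzofuranone, 7 bromochlorophenol, 8 its MOM ether, 9 2-arylbenzofuranone, 10 silyl enol ether (key-step precursor), 11 cyclopropane (key-step product), 12 cyclopropanol, 13 protected flavanone chloride, 14 homoallylic bromide, 15 its zinc reagent, 16 protected target, 17 tetrasilyl ether, 18 target.

## Analysis of the target

Target 18 is a flavanone, a 2-aryl-2,3-dihydro-4H-chromen-4-one. Ring A (C4a to C8a) carries hydroxyl groups at C5, C7 and C8; ring C holds O1, C2, C3 and the C4 ketone; ring B is a 4′-hydroxyphenyl group with a 3-methylbut-3-enyl chain at C3′. The only stereocentre is C2, of S configuration (priorities O1 > C1′ > C3 > H). It is benzylic, bound to O1 and β to the ketone, so base epimerises it through reversible retro-oxa-Michael ring opening, and strong acid can ionise it with help from the para oxygen of ring B. Ring A is a hydroxyhydroquinone (5-OH and 8-OH are para) and oxidises easily once free, most of all as a phenoxide. The 1,1-disubstituted alkene sits ortho to a phenol, so protic acid would give a tertiary cation that the phenol traps or that shifts the double bond, and the alkene is also a good partner for electrophilic carbenoids and metathesis catalysts. The synthesis therefore has to set C2 late and mildly, place the oxygens of ring A in the 5,7,8 pattern without ambiguity, and use protecting groups that come off without hydrogenation, strong base or strong protic acid. The feature used is that removal of C3 from ring C joins C2 and C4 into the 2,3-bond of a flat, aromatic 2-aryl-3-oxybenzofuran, so that C3 can be put back as a methylene across that bond while C2 becomes stereogenic in the same event.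

## Retrosynthetic reasoning

**18 from 16.** The last operation is removal of four methoxymethyl groups. Acetal protection is chosen because it survives the base, organozinc and palladium steps and can be removed without hydrogenation (alkene) and without base (C2, ring A). The forward step must avoid free strong protic acid, so cleavage goes through the silyl ethers 17 under buffered Lewis-acid conditions.

**16 from 13 and 15.** The C3′–CH2 bond of the side chain is cut. Carrying the alkene through the carbenoid step is rejected: an unhindered 1,1-disubstituted alkene would compete with, and probably outrun, the hindered tetrasubstituted furan double bond of 10. A chlorine atom at C3′ is an inert placeholder for every earlier reagent. The forward coupling has to activate an electron-rich aryl chloride next to an enolisable ketone; a base-free cross-coupling with the zinc reagent 15 is chosen because C2 is only endangered by base.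

**13 from 11 (through 12).** In the reverse sense the C2–H bond is removed and C2 is joined to C4, which contracts ring C to a furan ring fused to a cyclopropanol silyl ether. This maps the labile stereocentre onto a quaternary cyclopropane carbon that cannot epimerise. The forward reaction must break only the C1a–C6b bond of the cyclopropoxide (benzylic, oxygen-bearing carbanion rather than the primary CH2) and protonate C1a with inversion, which turns (1aR) into (2S).

**11 from 10.** Both bonds from the cyclopropane CH2 (the future C3) are cut, to C1a and to C6b. What remains is an achiral aromatic enol ether. This is the disconnection that carries the strategy: one carbon and the only stereocentre are introduced together. The forward reaction has to deliver methylene to one face of a tetrasubstituted double bond.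

**10 from 9, and 9 from 6 and 8.** The O–Si bond is cut first, then the C2–C1′ bond between the furanone and ring B. Cutting here makes the union of rings A and B a single coupling of two simple pieces. The stereolability of C2 in 9 is irrelevant, because silylation makes that carbon planar. The forward coupling must react at C–Br and leave C–Cl for later.

**6 from 5, 4, and 1 with 2 (through 3).** The acetals are exchanged for methyl ethers, because the 1,2,3,5-oxygenated benzene is available as 1. The furanone is cut at O1–C2 and C3–C3a, which leads to 1 and the two-carbon unit 2. The question of which ortho oxygen closes the ring is decided in 3 by loss of the methyl group that is flanked on both sides. The methyl-to-acetal exchange is placed after ring closure so that this choice stays fixed.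

**8 from 7, and 15 from 14.** One protection and one zinc insertion give the two small partners.

## Alternatives that were turned down

Alternative 1: Ring A is taken apart. The C5–C4a bond is formed last, by thermolysis of 3-(allyloxy)-4-{(2S)-2-[4-(tert-butyldimethylsilyloxy)-3-(3-methylbut-3-en-1-yl)phenyl]-4-oxo-3,4-dihydro-2H-pyran-6-yl}-4-hydroxycyclobut-2-en-1-one A2. On heating in toluene, A2 opens its four-membered ring, the ketene carbon so formed closes onto C5 of the pyranone ring in a 6π electrocyclisation (Moore cyclisation), and tautomerisation gives the hydroquinone (2S)-7-(allyloxy)-2-[4-(tert-butyldimethylsilyloxy)-3-(3-methylbut-3-en-1-yl)phenyl]-5,8-dihydroxychroman-4-one A1.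
- For it: all ring A oxygens of A1 arrive with their positions fixed by construction, and the thermal step has close analogy. On ring A regiocontrol it is stronger than the chosen route, which depends on a selective ortho-demethylation and a protecting-group exchange.
- Against it: C2 must already exist in the pyranone half of A2 and then survive metalation at C6 next to an enolisable ketone, a regioselective carbonyl addition on the four-membered ring, and heating. A1 is a free 5,8-hydroquinone with two different residual protecting groups, so two more deprotections follow.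
- Comparison: the sequence to A2 is clearly longer, and the stereocentre is exposed over many steps. The chosen route offers a stereocentre that is made in the bond-forming event three steps from the end.

Alternative 2: The C3–C4 bond is cut as an enol ether double bond, and the C2–O1 bond before it. The diene tert-butyl{[1-(2-{[(1S)-1-[4-(methoxymethoxy)-3-(3-methylbut-3-en-1-yl)phenyl]prop-2-en-1-yl]oxy}-3,4,6-tris(methoxymethoxy)phenyl)vinyl]oxy}dimethylsilane A4 would be closed with the second-generation Grubbs catalyst (H2IMes)(PCy3)Cl2Ru=CHPh, with loss of ethylene, to (2S)-4-(tert-butyldimethylsilyloxy)-5,7,8-tris(methoxymethoxy)-2-[4-(methoxymethoxy)-3-(3-methylbut-3-en-1-yl)phenyl]-2H-chromene A3. The stereocentre of A4 would be set earlier by a branched-selective allylic etherification with [Ir(cod)Cl]2 and a chiral phosphoramidite.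
- For it: the stereocentre of A4 comes from a reaction class with dependable enantioselection. On this point it is stronger than the chosen route, whose facial selectivity is unproven.
- Against it: the phenol oxygen that has to form the ether bond of A4 is flanked by an acyl group and an acetal oxygen and is a poor partner for the allylic substitution. Metathesis onto the 1,1-disubstituted, electron-rich silyl enol ether of A4 is slow, and the side-chain alkene of A4 is an olefin of the same substitution type, so the liability that forces the chain to be held back in the chosen route is present here too. A3 is a 2-aryl-2H-chromene that can open electrocyclically and lose C2.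
- Comparison: the step count is similar, but the risk is spread over three delicate steps. The chosen route concentrates it in one step on an easily made precursor.

Alternative 3: The C4–C4a bond is cut. The amide allyl 4-{(1S)-3-(dimethylamino)-3-oxo-1-[2,3,5-tris(allyloxy)phenoxy]propyl}-2-(3-methylbut-3-en-1-yl)phenyl carbonate A6 would be activated with Tf2O and 2-fluoropyridine to an O-triflyl iminium ion. The ring carbon ortho to the ether oxygen attacks it, and hydrolysis gives allyl 2-(3-methylbut-3-en-1-yl)-4-[(2S)-5,7,8-tris(allyloxy)-4-oxochroman-2-yl]phenyl carbonate A5.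
- For it: only one ring position of A6 can reach the electrophile, so the closure is regiochemically clean. The allyl groups of A5 come off at the end with Pd(PPh3)4 (zerovalent palladium) and a scavenger under neutral conditions, which suits the acid-sensitive alkene better than acetal cleavage; here it is stronger than the chosen route.
- Against it: the benzylic aryl ether stereocentre of A6 must be made beforehand with a hindered phenol and ionises easily. Under activation the β-aryloxy group can be expelled at the keteniminium stage, so elimination and racemisation threaten before A5 is reached. Tf2O meets four allyl groups and the 1,1-disubstituted alkene. A6 also needs the same awkward 2,3,5-trioxygenated phenol.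
- Comparison: A6 requires its own asymmetric multistep synthesis. The chosen route offers instead an achiral precursor in six steps and a key step that builds ring and stereocentre together.

Key step: step 7

## Route

Remark on the chemistry: the sense of induction of the dipeptide-bound zinc carbenoid on this substrate class cannot be predicted. Whichever ligand enantiomer shows attack on the required face in a test run is taken. The choice would be reversed if the ring opening in step 8 were found to go with retention.
Remark on the chemistry: 1, 2, 7 and 14 are taken as purchasable.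

Step 1
Reactants: 1 1,2,3,5-tetramethoxybenzene; 2 chloroacetyl chloride
Product: 4 4,6,7-trimethoxy-1-benzofuran-3(2H)-one, via chloromethyl ketone 3 (not isolated)
Conditions: AlCl3 (2.5 equiv), CH2Cl2, 0 °C to rt; aq. HCl work-up; then NaOAc, MeOH, reflux
Reagents that add atoms: none
Why: Friedel–Crafts acylation can only occur at the two equivalent free positions of 1; AlCl3 chelated between the new carbonyl and the adjacent methoxy group that is flanked on both sides (twisted out of plane, most basic) cleaves that ether in preference to the other ortho methoxy, so the phenol of 3 lies next to the 3-methoxy group. NaOAc then closes the furanone by a 5-exo-tet intramolecular Williamson reaction, which fixes the 4,6,7 pattern.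

Step 2
Reactants: 4 4,6,7-trimethoxy-1-benzofuran-3(2H)-one
Product: 5 4,6,7-trihydroxy-1-benzofuran-3(2H)-one
Conditions: BBr3 (4 equiv), CH2Cl2, −78 °C to rt; MeOH then H2O; argon, product used at once
Reagents that add atoms: none
Why: Lewis-acid ether cleavage: BBr3 complexes each aryl methyl ether and bromide removes the methyl group by SN2; the ketone and the ring CH2 are not affected, and the oxidation-prone triol is kept under argon.

Step 3
Reactants: 5 4,6,7-trihydroxy-1-benzofuran-3(2H)-one
Product: 6 4,6,7-tris(methoxymethoxy)-1-benzofuran-3(2H)-one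
Conditions: MOMCl (4 equiv), i-Pr2NEt (5 equiv), CH2Cl2/DMF, 0 °C to rt
Reagents that add atoms: chloromethyl methyl ether, COCCl
Why: Williamson-type O-alkylation of the three phenols with the reactive α-chloro ether; the hindered amine does not enolise C2 to a useful extent, so the phenols should react ahead of the enol oxygen.

Step 4
Reactants: 7 4-bromo-2-chlorophenol
Product: 8 4-bromo-2-chloro-1-(methoxymethoxy)benzene
Conditions: MOMCl (1.3 equiv), i-Pr2NEt (1.5 equiv), CH2Cl2, 0 °C to rt
Reagents that add atoms: chloromethyl methyl ether, COCCl
Why: Standard protection of a phenol as its methoxymethyl acetal (Williamson-type O-alkylation); both halogens are inert.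

Step 5
Reactants: 6 4,6,7-tris(methoxymethoxy)-1-benzofuran-3(2H)-one; 8 4-bromo-2-chloro-1-(methoxymethoxy)benzene
Product: 9 2-[3-chloro-4-(methoxymethoxy)phenyl]-4,6,7-tris(methoxymethoxy)-1-benzofuran-3(2H)-one (racemic; C2 stereolabile)
Conditions: Pd2(dba)3 (2.5 mol %), Xantphos (6 mol %), NaOt-Bu (2.2 equiv), toluene, 80 °C, argon; degassed aq. NH4Cl
Reagents that add atoms: none
Why: Palladium-catalysed α-arylation of a ketone enolate: zerovalent palladium with the wide-bite-angle diphosphine inserts into the C–Br bond and leaves C–Cl alone, the sodium enolate of 6 transmetalates and reductive elimination forms the C2–aryl bond. The more stabilised and more hindered enolate of 9 should resist a second arylation, and the new C2 centre is erased in step 6.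

Step 6
Reactants: 9 2-[3-chloro-4-(methoxymethoxy)phenyl]-4,6,7-tris(methoxymethoxy)-1-benzofuran-3(2H)-one
Product: 10 {2-[3-chloro-4-(methoxymethoxy)phenyl]-4,6,7-tris(methoxymethoxy)-1-benzofuran-3-yl}oxy(trimethyl)silane
Conditions: TMSCl (1.5 equiv), Et3N (2 equiv), CH2Cl2, 0 °C to rt; filtration through Celite, no aqueous work-up
Reagents that add atoms: chlorotrimethylsilane, C[Si](C)(C)Cl
Why: O-Silylation of the enol form: silicon binds the hard oxygen terminus and the product gains the aromatic benzofuran ring, so the tetrasubstituted enol ether should form regiospecifically.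

Step 7
Reactants: 10 {2-[3-chloro-4-(methoxymethoxy)phenyl]-4,6,7-tris(methoxymethoxy)-1-benzofuran-3-yl}oxy(trimethyl)silane
Product: 11 (1aR,6bR)-1a-[3-chloro-4-(methoxymethoxy)phenyl]-3,4,6-tris(methoxymethoxy)-6b-[(trimethylsilyl)oxy]-1a,6b-dihydro-1H-cyclopropa[b][1]benzofuran
Conditions: Et2Zn (2 equiv), CH2I2 (3 equiv), methyl N-(tert-butoxycarbonyl)valylprolinate (0.25–1.25 equiv; L,L or D,D, the enantiomer that delivers 11), CH2Cl2, −40 to −20 °C, argon; pyridine, then cold aq. NaHCO3
Reagents that add atoms: diiodomethane, ICI
Why: Proposed new method: the dipeptide-bound zinc carbenoid (ligand)ZnCH2I, formed from Et2Zn and CH2I2, transfers CH2 to the C2=C3 bond of the 3-silyloxybenzofuran through the concerted butterfly transition state of the Simmons–Smith reaction, so both new C–C bonds form on one face at once. The closest known reaction type is the dipeptide-mediated asymmetric Simmons–Smith cyclopropanation of aryl-conjugated silyl enol ethers of simple ketones; a tetrasubstituted enol ether bond inside a furan ring has not been shown. The three-membered ring closes by a [2+1] addition that can only give the cis-fused bicycle, so C1a and C6b are set together and their relative configuration is fixed by geometry. Their absolute configuration depends on which face of the flat benzofuran the chiral carbenoid approaches, that is on reagent control by the dipeptide, since the substrate has no stereocentre. The step needs chemoselectivity for this double bond, which is secured by its two oxygen donors and by the absence of any other alkene, the side chain being represented by chlorine. The benzene rings are not attacked by zinc carbenoids, and the modest aromatic stabilisation of the furan ring is what the electron-rich enol ether has to overcome. Pyridine at the quench binds ZnI2 so that the silyloxycyclopropane is not isomerised.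

Step 8
Reactants: 11 (1aR,6bR)-1a-[3-chloro-4-(methoxymethoxy)phenyl]-3,4,6-tris(methoxymethoxy)-6b-[(trimethylsilyl)oxy]-1a,6b-dihydro-1H-cyclopropa[b][1]benzofuran
Product: 13 (2S)-2-[3-chloro-4-(methoxymethoxy)phenyl]-5,7,8-tris(methoxymethoxy)-2,3-dihydro-4H-chromen-4-one, via cyclopropanol 12 (not isolated)
Conditions: K2CO3 (0.3 equiv), MeOH/THF 2:1, −20 to 0 °C; pH 7 phosphate buffer
Reagents that add atoms: none
Why: Base-induced cyclopropanol ring opening (homoenolate-type fragmentation): methoxide removes the silyl group, the cyclopropoxide of 12 breaks the C6b–C1a bond because the developing carbanion is benzylic and oxygen-substituted whereas the alternative is a primary CH2, and methanol protonates C1a from the rear (SE2 with inversion) as the five-membered ring becomes the six-membered ketone, so (1aR) gives (2S). Catalytic base, low temperature and a buffered quench limit retro-oxa-Michael opening of 13.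

Step 9
Reactants: 14 4-bromo-2-methylbut-1-ene
Product: 15 bromo(3-methylbut-3-en-1-yl)zinc (THF solution with LiCl, titrated)
Conditions: Zn dust (1.5 equiv, activated with BrCH2CH2Br and TMSCl), LiCl (1.1 equiv), THF, 25–40 °C
Reagents that add atoms: zinc, [Zn]
Why: Oxidative insertion of zinc into the primary C–Br bond, helped by LiCl which keeps the organozinc in solution; homoallylic zinc halides do not cyclise or lose β-hydride at this temperature.

Step 10
Reactants: 13 (2S)-2-[3-chloro-4-(methoxymethoxy)phenyl]-5,7,8-tris(methoxymethoxy)-2,3-dihydro-4H-chromen-4-one; 15 bromo(3-methylbut-3-en-1-yl)zinc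
Product: 16 (2S)-5,7,8-tris(methoxymethoxy)-2-[4-(methoxymethoxy)-3-(3-methylbut-3-en-1-yl)phenyl]-2,3-dihydro-4H-chromen-4-one
Conditions: Pd(OAc)2 (3 mol %), SPhos (6 mol %), THF, 25 to 45 °C, argon
Reagents that add atoms: none
Why: Negishi coupling: the electron-rich biarylphosphine lets zerovalent palladium insert into the aryl C–Cl bond, the primary alkylzinc transmetalates and reductive elimination forms the aryl–CH2 bond faster than β-hydride elimination. No base is present, so the enolisable ketone and the C2 centre are not endangered.

Step 11
Reactants: 16 (2S)-5,7,8-tris(methoxymethoxy)-2-[4-(methoxymethoxy)-3-(3-methylbut-3-en-1-yl)phenyl]-2,3-dihydro-4H-chromen-4-one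
Product: 18 (2S)-5,7,8-trihydroxy-2-[4-hydroxy-3-(3-methylbut-3-en-1-yl)phenyl]-2,3-dihydro-4H-chromen-4-one, via tetrakis(trimethylsilyl) ether 17 (not isolated)
Conditions: TMSOTf (10 equiv), 2,2′-bipyridyl (15 equiv), MeCN, 0 °C to rt; then H2O, rt; argon, degassed solvents
Reagents that add atoms: none
Why: Lewis-acid-mediated cleavage of aryl methoxymethyl ethers: TMSOTf buffered by 2,2′-bipyridyl converts each acetal into the aryl silyl ether while the methoxymethyl cation is trapped on nitrogen, and water then hydrolyses 17. No free strong protic acid is present, so the alkene next to the new phenol should not be protonated and C2 is not touched.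

## Compound list

1 | 1,2,3,5-tetramethoxybenzene | COc1cc(OC)c(OC)c(OC)c1 | starting material
2 | chloroacetyl chloride | O=C(Cl)CCl | starting material
3 | 2-chloro-1-(2-hydroxy-3,4,6-trimethoxyphenyl)ethan-1-one | COc1cc(OC)c(C(=O)CCl)c(O)c1OC | intermediate (not isolated)
4 | 4,6,7-trimethoxy-1-benzofuran-3(2H)-one | COc1cc(OC)c2c(c1OC)OCC2=O | intermediate
5 | 4,6,7-trihydroxy-1-benzofuran-3(2H)-one | O=C1COc2c(O)c(O)cc(O)c12 | intermediate
6 | 4,6,7-tris(methoxymethoxy)-1-benzofuran-3(2H)-one | O=C1COc2c(OCOC)c(OCOC)cc(OCOC)c12 | intermediate
7 | 4-bromo-2-chlorophenol | Oc1ccc(Br)cc1Cl | starting material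
8 | 4-bromo-2-chloro-1-(methoxymethoxy)benzene | COCOc1ccc(Br)cc1Cl | intermediate
9 | 2-[3-chloro-4-(methoxymethoxy)phenyl]-4,6,7-tris(methoxymethoxy)-1-benzofuran-3(2H)-one (racemic) | COCOc1ccc(C2Oc3c(OCOC)c(OCOC)cc(OCOC)c3C2=O)cc1Cl | intermediate
10 | {2-[3-chloro-4-(methoxymethoxy)phenyl]-4,6,7-tris(methoxymethoxy)-1-benzofuran-3-yl}oxy(trimethyl)silane | COCOc1ccc(-c2oc3c(OCOC)c(OCOC)cc(OCOC)c3c2O[Si](C)(C)C)cc1Cl | intermediate
11 | (1aR,6bR)-1a-[3-chloro-4-(methoxymethoxy)phenyl]-3,4,6-tris(methoxymethoxy)-6b-[(trimethylsilyl)oxy]-1a,6b-dihydro-1H-cyclopropa[b][1]benzofuran | COCOc1ccc([C@]23C[C@@]2(O[Si](C)(C)C)c2c(OCOC)cc(OCOC)c(OCOC)c2O3)cc1Cl | intermediate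
12 | (1aR,6bR)-1a-[3-chloro-4-(methoxymethoxy)phenyl]-3,4,6-tris(methoxymethoxy)-1a,6b-dihydro-1H-cyclopropa[b][1]benzofuran-6b-ol | COCOc1ccc([C@]23C[C@@]2(O)c2c(OCOC)cc(OCOC)c(OCOC)c2O3)cc1Cl | intermediate (not isolated)
13 | (2S)-2-[3-chloro-4-(methoxymethoxy)phenyl]-5,7,8-tris(methoxymethoxy)-2,3-dihydro-4H-chromen-4-one | COCOc1ccc([C@@H]2CC(=O)c3c(OCOC)cc(OCOC)c(OCOC)c3O2)cc1Cl | intermediate
14 | 4-bromo-2-methylbut-1-ene | C=C(C)CCBr | starting material
15 | bromo(3-methylbut-3-en-1-yl)zinc | C=C(C)CC[Zn]Br | intermediate
16 | (2S)-5,7,8-tris(methoxymethoxy)-2-[4-(methoxymethoxy)-3-(3-methylbut-3-en-1-yl)phenyl]-2,3-dihydro-4H-chromen-4-one | C=C(C)CCc1cc([C@@H]2CC(=O)c3c(OCOC)cc(OCOC)c(OCOC)c3O2)ccc1OCOC | intermediate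
17 | (2S)-2-[3-(3-methylbut-3-en-1-yl)-4-[(trimethylsilyl)oxy]phenyl]-5,7,8-tris[(trimethylsilyl)oxy]-2,3-dihydro-4H-chromen-4-one | C=C(C)CCc1cc([C@@H]2CC(=O)c3c(O[Si](C)(C)C)cc(O[Si](C)(C)C)c(O[Si](C)(C)C)c3O2)ccc1O[Si](C)(C)C | intermediate (not isolated)
18 | (2S)-5,7,8-trihydroxy-2-[4-hydroxy-3-(3-methylbut-3-en-1-yl)phenyl]-2,3-dihydro-4H-chromen-4-one | C=C(C)CCc1cc([C@@H]2CC(=O)c3c(O)cc(O)c(O)c3O2)ccc1O | target

## Step count and least certain steps

Total: 11 steps. Longest linear sequence: 9 steps (steps 1, 2, 3, 5, 6, 7, 8, 10, 11); steps 4 and 9 are single-step side branches.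

**Step 7 (key step).** The most likely failures are poor facial selectivity and low conversion. The double bond is tetrasubstituted and flanked by an aryl group and a peri acetal, and the acetal oxygens can bind zinc and steer an unligated, non-selective background reaction. Fallback by known chemistry, from 10 back to 13: cyclopropanation with the more reactive achiral carbenoid CF3CO2ZnCH2I (Et2Zn, CF3CO2H, CH2I2, CH2Cl2, 0 °C) should give racemic cis-1a-[3-chloro-4-(methoxymethoxy)phenyl]-3,4,6-tris(methoxymethoxy)-6b-[(trimethylsilyl)oxy]-1a,6b-dihydro-1H-cyclopropa[b][1]benzofuran F1. Opening as in step 8 gives racemic 2-[3-chloro-4-(methoxymethoxy)phenyl]-5,7,8-tris(methoxymethoxy)-2,3-dihydro-4H-chromen-4-one F2. Kinetic resolution by asymmetric transfer hydrogenation with RuCl(p-cymene)[(R,R)-TsDPEN] and HCO2H/Et3N is expected, by the usual aryl ketone model, to reduce the (2R)-ketone to cis-(2R,4R)-2-[3-chloro-4-(methoxymethoxy)phenyl]-5,7,8-tris(methoxymethoxy)-3,4-dihydro-2H-chromen-4-ol F3 and leave the (2S)-ketone, which is 13.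

**Step 8.** Enantiopurity may be lost by base-induced retro-oxa-Michael opening and reclosure of the product, by incomplete inversion in the protonation, or by cleavage toward the CH2 carbon. Fallback by reductive interception, from 11 back to 13: the opening is run with NaBH4 present (K2CO3, NaBH4, MeOH/THF, −20 °C), so that the ketone is reduced as it forms to (2S,4S)-2-[3-chloro-4-(methoxymethoxy)phenyl]-5,7,8-tris(methoxymethoxy)-3,4-dihydro-2H-chromen-4-ol F4 (its C4 epimer serves equally). F4 cannot ring-open, and it is reoxidised under neutral conditions with Dess–Martin periodinane and NaHCO3 to 13.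

**Step 5.** Aldol self-condensation of the furanone under NaOt-Bu, over-arylation at C2, and air oxidation of the product at C2 are the likely problems. Fallback without strong base, from 6 back to 9: 6 is silylated (TMSCl, Et3N) to [4,6,7-tris(methoxymethoxy)-1-benzofuran-3-yl]oxy(trimethyl)silane F5, and this enol silane is coupled with one equivalent of 8 under fluoride activation (Pd(dba)2, P(t-Bu)3, ZnF2, CsF, DMF, 70 °C), the C–Br bond reacting ahead of C–Cl.

**Step 10.** Oxidative addition into the hindered, electron-rich C–Cl bond may be slow, the enolisable ketone may protonate the zinc reagent, and ZnBrCl may assist ring opening at C2 on prolonged warming. Fallback by moving the coupling ahead of the ring expansion, from 11 back to 16: 11 has no ketone and its stereocentres are quaternary. It is coupled with 15 (Pd(OAc)2, SPhos, THF) to (1aR,6bR)-3,4,6-tris(methoxymethoxy)-1a-[4-(methoxymethoxy)-3-(3-methylbut-3-en-1-yl)phenyl]-6b-[(trimethylsilyl)oxy]-1a,6b-dihydro-1H-cyclopropa[b][1]benzofuran F6, which is opened with K2CO3 in MeOH as in step 8 to give 16. This works because the alkene is then only exposed to base, not to a carbenoid.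

**Step 11.** Cleavage of four acetals may be incomplete, adventitious acid may drive cyclisation of the freed 4′-phenol onto the alkene or migration of the double bond, and free ring A may oxidise in air. Fallback by changing to fluoride-labile protection before the alkene is installed, from 13 back to 18: the acetals are removed while no alkene is present (HCl, MeOH, 40 °C) to give (2S)-2-(3-chloro-4-hydroxyphenyl)-5,7,8-trihydroxy-2,3-dihydro-4H-chromen-4-one F7. Silylation (TBSOTf, 2,6-lutidine, CH2Cl2, 0 °C, which also reaches the chelated 5-hydroxyl and avoids a basic medium) gives (2S)-5,7,8-tris[(tert-butyldimethylsilyl)oxy]-2-{4-[(tert-butyldimethylsilyl)oxy]-3-chlorophenyl}-2,3-dihydro-4H-chromen-4-one F8. Negishi coupling with 15 as in step 10 gives (2S)-5,7,8-tris[(tert-butyldimethylsilyl)oxy]-2-{4-[(tert-butyldimethylsilyl)oxy]-3-(3-methylbut-3-en-1-yl)phenyl}-2,3-dihydro-4H-chromen-4-one F9, and Et3N·3HF in THF releases 18 without strong acid or base.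

## Further compounds

F1 | step 7 | racemic cis-1a-[3-chloro-4-(methoxymethoxy)phenyl]-3,4,6-tris(methoxymethoxy)-6b-[(trimethylsilyl)oxy]-1a,6b-dihydro-1H-cyclopropa[b][1]benzofuran | COCOc1ccc(C23CC2(O[Si](C)(C)C)c2c(OCOC)cc(OCOC)c(OCOC)c2O3)cc1Cl
F2 | step 7 | racemic 2-[3-chloro-4-(methoxymethoxy)phenyl]-5,7,8-tris(methoxymethoxy)-2,3-dihydro-4H-chromen-4-one | COCOc1ccc(C2CC(=O)c3c(OCOC)cc(OCOC)c(OCOC)c3O2)cc1Cl
F3 | step 7 | (2R,4R)-2-[3-chloro-4-(methoxymethoxy)phenyl]-5,7,8-tris(methoxymethoxy)-3,4-dihydro-2H-chromen-4-ol | COCOc1ccc([C@H]2C[C@@H](O)c3c(OCOC)cc(OCOC)c(OCOC)c3O2)cc1Cl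
F4 | step 8 | (2S,4S)-2-[3-chloro-4-(methoxymethoxy)phenyl]-5,7,8-tris(methoxymethoxy)-3,4-dihydro-2H-chromen-4-ol | COCOc1ccc([C@@H]2C[C@H](O)c3c(OCOC)cc(OCOC)c(OCOC)c3O2)cc1Cl
F5 | step 5 | [4,6,7-tris(methoxymethoxy)-1-benzofuran-3-yl]oxy(trimethyl)silane | COCOc1cc(OCOC)c2c(O[Si](C)(C)C)coc2c1OCOC
F6 | step 10 | (1aR,6bR)-3,4,6-tris(methoxymethoxy)-1a-[4-(methoxymethoxy)-3-(3-methylbut-3-en-1-yl)phenyl]-6b-[(trimethylsilyl)oxy]-1a,6b-dihydro-1H-cyclopropa[b][1]benzofuran | C=C(C)CCc1cc([C@]23C[C@@]2(O[Si](C)(C)C)c2c(OCOC)cc(OCOC)c(OCOC)c2O3)ccc1OCOC
F7 | step 11 | (2S)-2-(3-chloro-4-hydroxyphenyl)-5,7,8-trihydroxy-2,3-dihydro-4H-chromen-4-one | Oc1ccc([C@@H]2CC(=O)c3c(O)cc(O)c(O)c3O2)cc1Cl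
F8 | step 11 | (2S)-5,7,8-tris[(tert-butyldimethylsilyl)oxy]-2-{4-[(tert-butyldimethylsilyl)oxy]-3-chlorophenyl}-2,3-dihydro-4H-chromen-4-one | CC(C)(C)[Si](C)(C)Oc1ccc([C@@H]2CC(=O)c3c(O[Si](C)(C)C(C)(C)C)cc(O[Si](C)(C)C(C)(C)C)c(O[Si](C)(C)C(C)(C)C)c3O2)cc1Cl
F9 | step 11 | (2S)-5,7,8-tris[(tert-butyldimethylsilyl)oxy]-2-{4-[(tert-butyldimethylsilyl)oxy]-3-(3-methylbut-3-en-1-yl)phenyl}-2,3-dihydro-4H-chromen-4-one | C=C(C)CCc1cc([C@@H]2CC(=O)c3c(O[Si](C)(C)C(C)(C)C)cc(O[Si](C)(C)C(C)(C)C)c(O[Si](C)(C)C(C)(C)C)c3O2)ccc1O[Si](C)(C)C(C)(C)C
A1 | alternative 1 | (2S)-7-(allyloxy)-2-[4-(tert-butyldimethylsilyloxy)-3-(3-methylbut-3-en-1-yl)phenyl]-5,8-dihydroxychroman-4-one | C=C(C)CCc1cc([C@@H]2CC(=O)c3c(O)cc(OCC=C)c(O)c3O2)ccc1O[Si](C)(C)C(C)(C)C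
A2 | alternative 1 | 3-(allyloxy)-4-{(2S)-2-[4-(tert-butyldimethylsilyloxy)-3-(3-methylbut-3-en-1-yl)phenyl]-4-oxo-3,4-dihydro-2H-pyran-6-yl}-4-hydroxycyclobut-2-en-1-one (carbinol centre unspecified) | C=CCOC1=CC(=O)C1(O)C1=CC(=O)C[C@@H](c2ccc(O[Si](C)(C)C(C)(C)C)c(CCC(C)=C)c2)O1
A3 | alternative 2 | (2S)-4-(tert-butyldimethylsilyloxy)-5,7,8-tris(methoxymethoxy)-2-[4-(methoxymethoxy)-3-(3-methylbut-3-en-1-yl)phenyl]-2H-chromene | C=C(C)CCc1cc([C@@H]2C=C(O[Si](C)(C)C(C)(C)C)c3c(OCOC)cc(OCOC)c(OCOC)c3O2)ccc1OCOC
A4 | alternative 2 | tert-butyl{[1-(2-{[(1S)-1-[4-(methoxymethoxy)-3-(3-methylbut-3-en-1-yl)phenyl]prop-2-en-1-yl]oxy}-3,4,6-tris(methoxymethoxy)phenyl)vinyl]oxy}dimethylsilane | C=C(O[Si](C)(C)C(C)(C)C)c1c(OCOC)cc(OCOC)c(OCOC)c1O[C@@H](C=C)c1ccc(OCOC)c(CCC(C)=C)c1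
A5 | alternative 3 | allyl 2-(3-methylbut-3-en-1-yl)-4-[(2S)-5,7,8-tris(allyloxy)-4-oxochroman-2-yl]phenyl carbonate | C=C(C)CCc1cc([C@@H]2CC(=O)c3c(OCC=C)cc(OCC=C)c(OCC=C)c3O2)ccc1OC(=O)OCC=C
A6 | alternative 3 | allyl 4-{(1S)-3-(dimethylamino)-3-oxo-1-[2,3,5-tris(allyloxy)phenoxy]propyl}-2-(3-methylbut-3-en-1-yl)phenyl carbonate | CN(C)C(=O)C[C@H](Oc1cc(OCC=C)cc(OCC=C)c1OCC=C)c1ccc(OC(=O)OCC=C)c(CCC(C)=C)c1
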